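The butenolide ring (O1, C2, C3, C4, C5) carries oxygen on both C4 and C5, so its carbonyl carbon C2 is first installed as a cyclic carbonate bridging these two enol oxygens. The key step is a DMAP-triggered 1,3-O-to-C carboxyl shift: the carbonate ring opens, the C3 enolate carbon attacks C2, and the 3-methyltetronic acid ring closes with the E-configured exocyclic C5 alkene and the C4 hydroxyl in place for stearoylation. The precursor, a 4-ethylidene-5-alkylidene-1,3-dioxolan-2-one, comes from E-selective enolization of an alkynyl ketone, Boc trapping and Ph3PAuNTf2-catalysed cyclization; the chain derives from farnesyl bromide and 3-furanmethanol, its stereocentre from asymmetric hydrogenation.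

Key step: step 10

Labels used below: ring atoms O1, C2 (C=O), C3 (C–CH3), C4 (C–O-acyl), C5; C1′ is the exocyclic CH and C2′ the methyl-bearing stereocentre (S). The target has C2′ trans to O1 across C5=C1′ (E).

Assumption: Ru(OAc)2[(S)-BINAP] is taken to reduce the (E)-2-methyl-2-alken-1-ol terminus with the facial sense it shows for geraniol, which corresponds to 2′S; if the sense proves opposite, the (R)-ligand is used.

Step 1
Reactants: 1 3-furanmethanol
Product: 2 3-(chloromethyl)furan
Conditions: SOCl2, pyridine, Et2O, 0 °C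
Reagents that add atoms: thionyl chloride, O=S(Cl)Cl
Why: Chlorodehydroxylation of the primary furylmethyl alcohol through its chlorosulfite; the labile chloride is used at once.

Step 2
Reactants: 2 3-(chloromethyl)furan; 3 (2E,6E)-farnesyl bromide
Product: 5 ambliofuran [3-((3E,7E)-4,8,12-trimethyltrideca-3,7,11-trienyl)furan], via 3-furylmethylmagnesium chloride 4 (not isolated)
Conditions: Mg, THF, 0 °C; then 3, Li2CuCl4 (cat.), THF, 0 °C
Reagents that add atoms: none
Why: Copper-catalysed coupling of a Grignard reagent with a primary allylic bromide joins the furylmethyl carbon to C1 of farnesyl in the direct (SN2) sense with retention of both E olefins.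

Step 3
Reactants: 5 ambliofuran
Product: 6 (2E,6E,10E)-13-(furan-3-yl)-2,6,10-trimethyltrideca-2,6,10-trien-1-ol
Conditions: SeO2 (cat.), t-BuOOH, salicylic acid (cat.), CH2Cl2, 0 °C to rt, partial conversion
Reagents that add atoms: selenium dioxide, O=[Se]=O (catalytic oxygen carrier); tert-butyl hydroperoxide, CC(C)(C)OO (terminal oxygen source)
Why: SeO2 allylic oxidation (ene reaction, then [2,3]-sigmatropic shift) attacks the E-methyl of the terminal isopropylidene, the most accessible olefin, and should give the (E)-allylic alcohol while the inner olefins and the furan are spared at partial conversion.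

Step 4
Reactants: 6 the (2E)-allylic alcohol
Product: 7 (2S,6E,10E)-13-(furan-3-yl)-2,6,10-trimethyltrideca-6,10-dien-1-ol
Conditions: H2 (30–100 atm), Ru(OAc)2[(S)-BINAP] (0.5 mol %), MeOH, rt
Reagents that add atoms: none
Why: Hydroxyl-directed BINAP–ruthenium asymmetric hydrogenation reduces only the allylic-alcohol olefin, the ligand choosing the face and so setting the C2′ (S) methyl stereocentre; the isolated trisubstituted olefins and the furan cannot bind in the directed mode.

Step 5
Reactants: 7 the (S)-alcohol
Product: 8 3-[(3E,7E,12S)-13-iodo-4,8,12-trimethyltrideca-3,7-dien-1-yl]furan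
Conditions: I2, PPh3, imidazole, CH2Cl2, 0 °C to rt
Reagents that add atoms: iodine, II
Why: Appel-type iodination substitutes the primary carbinol carbon by SN2 without touching the adjacent stereocentre.

Step 6
Reactants: 9 but-2-ynoic acid; 10 N,O-dimethylhydroxylamine hydrochloride
Product: 11 N-methoxy-N-methylbut-2-ynamide
Conditions: EDC·HCl, 4-methylmorpholine, CH2Cl2, 0 °C to rt
Reagents that add atoms: none
Why: Carbodiimide amidation gives the Weinreb amide, which stops an organolithium addition at the ketone stage.

Step 7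
Reactants: 8 the iodide; 11 the Weinreb amide
Product: 13 (6S,10E,14E)-17-(furan-3-yl)-6,10,14-trimethylheptadeca-10,14-dien-2-yn-4-one, via primary alkyllithium 12 (not isolated)
Conditions: t-BuLi (2.1 equiv), Et2O/pentane, −78 °C; then 11, −78 °C; aqueous quench
Reagents that add atoms: none
Why: Iodine–lithium exchange gives the alkyllithium, which adds once to the Weinreb amide (stable chelate) so that the alkynyl ketone appears only on quench; the stereocentre is β to the reacting carbon and is not affected.

Step 8
Reactants: 13 the alkynyl ketone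
Product: 15 tert-butyl (4E,6S,10E,14E)-17-(furan-3-yl)-6,10,14-trimethylheptadeca-4,10,14-trien-2-yn-4-yl carbonate, via lithium E-enolate 14 (not isolated)
Conditions: LiHMDS, Et3N, toluene, −78 °C (ketone added to base); then DMPU, Boc2O, −78 to −20 °C
Reagents that add atoms: di-tert-butyl dicarbonate, CC(C)(C)OC(=O)OC(=O)OC(C)(C)C
Why: Kinetic enolization by amine-solvated LiHMDS through a closed transition state is E(O)-selective for acyclic ketones, here reinforced because the rod-like propynyl group exerts no allylic strain on the chain placed cis to it, and O-acylation of the enolate by Boc2O fixes that geometry (chain trans to the enol oxygen).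

Step 9
Reactants: 15 the E-enol tert-butyl carbonate
Product: 16 (4Z,5E)-4-ethylidene-5-[(2S,6E,10E)-13-(furan-3-yl)-2,6,10-trimethyltrideca-6,10-dien-1-ylidene]-1,3-dioxolan-2-one
Conditions: Ph3PAuNTf2 (2 mol %), CH2Cl2, 0 °C to rt
Reagents that add atoms: none
Why: Monovalent gold activates the alkyne, the Boc carbonyl oxygen adds 5-exo-dig anti to gold at the alkyne carbon next to the enol carbon, isobutene is lost and protodeauration gives the cyclic carbonate (the known cyclization of alkynyl tert-butyl carbonates); this sets the Z-ethylidene and leaves the E-enol olefin untouched.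

Step 10
Reactants: 16 the bis-alkylidene cyclic carbonate
Product: 18 (5E)-4-hydroxy-3-methyl-5-[(2S,6E,10E)-13-(furan-3-yl)-2,6,10-trimethyltrideca-6,10-dien-1-ylidene]furan-2(5H)-one, via acylpyridinium dienolate 17 (not isolated)
Conditions: DMAP (0.2 equiv), iPr2NEt (1.2 equiv), MeCN, 0 °C to rt; cold aq. citric acid work-up; used directly
Reagents that add atoms: none
Why: Proposed new method: DMAP adds to the strained carbonate carbonyl C2 and the ring opens reversibly to an N-acylpyridinium carbonate on O1 paired with the C3=C4–O dienolate (17), whose carbon C3 attacks C2, expels DMAP and forms the C2–C3 bond, the β-keto lactone then enolizing to the tetronate held as its ammonium salt; the closest known reactions are the DMAP-catalysed Steglich-type O-to-C carboxyl shift of enol carbonates and the base-induced rearrangement of α-alkylidene cyclic carbonates to tetronic acids by intramolecular Claisen condensation. The butenolide ring closes in the formally 5-(enolendo)-exo-trig mode common to Dieckmann closures of tetronic acids. No stereocentre is formed; C2′ is untouched and the C5=C1′ bond keeps its E geometry because on the productive path it stays an enol acyl unit and never becomes an enolate. The step needs regioselectivity between C-acylation at C3 and, after the alternative ring opening, at C1′; the E geometry of the substrate secures it, since C3 carries only methyl and hydrogen with the hydrogen turned inward toward the tether, whereas C1′ carries the α-branched chain turned inward, so closure at C1′ is sterically blocked and that zwitterion returns to 16.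

Step 11
Reactants: 18 the tetronic acid; 19 stearoyl chloride
Product: 20 the target, (5E)-5-[(2S,6E,10E)-13-(furan-3-yl)-2,6,10-trimethyltrideca-6,10-dien-1-ylidene]-4-methyl-5-oxo-2,5-dihydrofuran-3-yl octadecanoate
Conditions: 19 (1.05 equiv), iPr2NEt, CH2Cl2, −40 °C
Reagents that add atoms: none
Why: O-acylation of the acidic 4-OH of the tetronic acid by the acyl chloride; C-acylation at C3 is blocked by the methyl group, and leaving out any nucleophilic catalyst avoids addition–elimination at C1′ that could erode the E geometry.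

Compound list
1 | 3-furanmethanol | OCc1ccoc1 | starting material
2 | 3-(chloromethyl)furan | ClCc1ccoc1 | intermediate
3 | (2E,6E)-farnesyl bromide | CC(C)=CCC/C(C)=C/CC/C(C)=C/CBr | starting material
4 | 3-furylmethylmagnesium chloride | Cl[Mg]Cc1ccoc1 | intermediate (not isolated)
5 | ambliofuran, 3-[(3E,7E)-4,8,12-trimethyltrideca-3,7,11-trien-1-yl]furan | CC(C)=CCC/C(C)=C/CC/C(C)=C/CCc1ccoc1 | intermediate
6 | (2E,6E,10E)-13-(furan-3-yl)-2,6,10-trimethyltrideca-2,6,10-trien-1-ol | OC/C(C)=C/CC/C(C)=C/CC/C(C)=C/CCc1ccoc1 | intermediate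
7 | (2S,6E,10E)-13-(furan-3-yl)-2,6,10-trimethyltrideca-6,10-dien-1-ol | OC[C@@H](C)CCC/C(C)=C/CC/C(C)=C/CCc1ccoc1 | intermediate
8 | 3-[(3E,7E,12S)-13-iodo-4,8,12-trimethyltrideca-3,7-dien-1-yl]furan | IC[C@@H](C)CCC/C(C)=C/CC/C(C)=C/CCc1ccoc1 | intermediate
9 | but-2-ynoic acid | CC#CC(O)=O | starting material
10 | N,O-dimethylhydroxylamine hydrochloride | CNOC.Cl | starting material
11 | N-methoxy-N-methylbut-2-ynamide | CC#CC(=O)N(C)OC | intermediate
12 | primary alkyllithium from 8 (same spatial arrangement at the stereocentre) | [Li]C[C@@H](C)CCC/C(C)=C/CC/C(C)=C/CCc1ccoc1 | intermediate (not isolated)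
13 | (6S,10E,14E)-17-(furan-3-yl)-6,10,14-trimethylheptadeca-10,14-dien-2-yn-4-one | CC#CC(=O)C[C@@H](C)CCC/C(C)=C/CC/C(C)=C/CCc1ccoc1 | intermediate
14 | lithium (4E)-enolate of 13 (chain trans to O) | [Li]O/C(C#CC)=C/[C@@H](C)CCC/C(C)=C/CC/C(C)=C/CCc1ccoc1 | intermediate (not isolated)
15 | tert-butyl (4E,6S,10E,14E)-17-(furan-3-yl)-6,10,14-trimethylheptadeca-4,10,14-trien-2-yn-4-yl carbonate | CC(C)(C)OC(=O)O/C(C#CC)=C/[C@@H](C)CCC/C(C)=C/CC/C(C)=C/CCc1ccoc1 | intermediate
16 | (4Z,5E)-4-ethylidene-5-[(2S,6E,10E)-13-(furan-3-yl)-2,6,10-trimethyltrideca-6,10-dien-1-ylidene]-1,3-dioxolan-2-one | O=C1O/C(=C/[C@@H](C)CCC/C(C)=C/CC/C(C)=C/CCc2ccoc2)/C(=C/C)O1 | intermediate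
17 | ring-opened zwitterion: 4-(dimethylamino)pyridinium-1-carbonyl on O1, (Z)-enolate at C3=C4–O | C/C=C(\[O-])/C(OC(=O)[n+]1ccc(cc1)N(C)C)=C\[C@@H](C)CCC/C(C)=C/CC/C(C)=C/CCc1ccoc1 | intermediate (not isolated)
18 | (5E)-4-hydroxy-3-methyl-5-[(2S,6E,10E)-13-(furan-3-yl)-2,6,10-trimethyltrideca-6,10-dien-1-ylidene]furan-2(5H)-one | OC1=C(C)C(=O)O/C1=C/[C@@H](C)CCC/C(C)=C/CC/C(C)=C/CCc1ccoc1 | intermediate
19 | stearoyl chloride (octadecanoyl chloride) | CCCCCCCCCCCCCCCCCC(Cl)=O | starting material
20 | (5E)-5-[(2S,6E,10E)-13-(furan-3-yl)-2,6,10-trimethyltrideca-6,10-dien-1-ylidene]-4-methyl-5-oxo-2,5-dihydrofuran-3-yl octadecanoate | CCCCCCCCCCCCCCCCCC(=O)OC1=C(C)C(=O)O/C1=C/[C@@H](C)CCC/C(C)=C/CC/C(C)=C/CCc1ccoc1 | target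

Total step count: 11. Longest linear sequence: 10 steps (1 → 2 → 5 → 6 → 7 → 8 → 13 → 15 → 16 → 18 → 20); step 6 is a one-step side branch.

Steps most likely to fail

1. Step 10 (Proposed new method). The carbonate may open toward the C1′ enolate and form the carbon–carbon bond there, or the zwitterion may re-close to 16 faster than it C-acylates so that turnover stalls. Long exposure to the nucleophilic catalyst could also let the E-olefin equilibrate. The fallback uses known chemistry, sets out from ynone 13 and comes back at tetronic acid 18. Ketone 13 is enolized E-selectively as in step 8 but silylated (LiHMDS, Et3N, toluene, −78 °C; TIPSOTf) to the (E)-triisopropylsilyl enol ether F1. Ph3PAuNTf2-catalysed hydration of the enyne (H2O, dioxane, rt) places the ketone at the alkyne carbon next to the enol carbon and gives the (E)-2-silyloxy enone F2. Fluoride-mediated O-acylation (TASF, 4-nitrophenyl chloroformate, THF, −78 °C) converts it with retention into the 4-nitrophenyl enol carbonate F3. LiHMDS (THF, −78 °C) then closes the same C2–C3 bond by intramolecular Claisen (Dieckmann-type) condensation. Regiochemistry is unambiguous because only C3 is enolizable and only O1 carries the carbonate, and 4-nitrophenoxide leaves in preference to the enol oxygen.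

2. Step 8. E(O)-selectivity may be lost through enolate equilibration, or Boc2O may acylate at carbon instead of oxygen, which would carry the wrong olefin geometry into every later compound. The fallback sets the geometry by a stereospecific elimination; it sets out from alcohol 7 and comes back at target 20. Dess–Martin oxidation gives the (S)-aldehyde F4. Horner–Wadsworth–Emmons reaction with diethyl (2-oxobutyl)phosphonate (Ba(OH)2, wet THF) gives the (E)-enone F5. Nucleophilic epoxidation (t-BuOOH, DBU, CH2Cl2) gives the trans-epoxy ketone F6, as both trans diastereomers, whose two ring centres disappear later. CO2 (1 atm) with n-Bu4NBr inserts with net retention to the trans cyclic carbonate F7. LiHMDS (THF, −78 to 0 °C) closes the tetronate ring, again by C2–C3 bond formation (carbonate Claisen with release of the C1′ alkoxide), to the threo 5-(1-hydroxyalkyl)tetronic acid F8. Stearoyl chloride 19 with iPr2NEt at −40 °C acylates the acidic 4-OH to give F9. The Burgess reagent (toluene, 50 °C) effects syn-elimination across C5–C1′, which from the threo series places C2′ cis to C4 and gives 20.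

3. Step 4. Enantioface selection on the 2-methyl-2-alkenol may be insufficient or reversed, or the olefin may migrate before reduction, which would compromise the single stereocentre. The fallback moves the hydrogenation to the substrate class for which this catalyst is best established; it sets out from allylic alcohol 6 and comes back at alcohol 7. MnO2 (CH2Cl2) gives the (E)-enal F10. Ag2O (AgNO3, NaOH, aq. EtOH) gives the (E)-2-methyl-2-enoic acid F11. Ru(OAc)2[(S)-BINAP] with H2 in MeOH reduces this tiglic-acid-type olefin to the (S)-acid F12 (same ligand-sense caveat as in the assumption). LiAlH4 (Et2O, 0 °C) returns 7.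

Further compounds
F1 | step 10 | (4E,6S,10E,14E)-17-(furan-3-yl)-6,10,14-trimethyl-4-(triisopropylsilyloxy)heptadeca-4,10,14-trien-2-yne | CC(C)[Si](C(C)C)(C(C)C)O/C(C#CC)=C/[C@@H](C)CCC/C(C)=C/CC/C(C)=C/CCc1ccoc1
F2 | step 10 | (4E,6S,10E,14E)-17-(furan-3-yl)-6,10,14-trimethyl-4-(triisopropylsilyloxy)heptadeca-4,10,14-trien-3-one | CC(C)[Si](C(C)C)(C(C)C)O/C(C(=O)CC)=C/[C@@H](C)CCC/C(C)=C/CC/C(C)=C/CCc1ccoc1
F3 | step 10 | 4-nitrophenyl (4E,6S,10E,14E)-17-(furan-3-yl)-6,10,14-trimethyl-3-oxoheptadeca-4,10,14-trien-4-yl carbonate | O=C(Oc1ccc(cc1)[N+](=O)[O-])O/C(C(=O)CC)=C/[C@@H](C)CCC/C(C)=C/CC/C(C)=C/CCc1ccoc1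
F4 | step 8 | (2S,6E,10E)-13-(furan-3-yl)-2,6,10-trimethyltrideca-6,10-dienal | O=C[C@@H](C)CCC/C(C)=C/CC/C(C)=C/CCc1ccoc1
F5 | step 8 | (4E,6S,10E,14E)-17-(furan-3-yl)-6,10,14-trimethylheptadeca-4,10,14-trien-3-one | CCC(=O)/C=C/[C@@H](C)CCC/C(C)=C/CC/C(C)=C/CCc1ccoc1
F6 | step 8 | trans-4,5-epoxy ketone from F5 (one of the two trans diastereomers shown) | CCC(=O)[C@H]1O[C@@H]1[C@@H](C)CCC/C(C)=C/CC/C(C)=C/CCc1ccoc1
F7 | step 8 | trans-4-propanoyl-5-[(2S,6E,10E)-chain]-1,3-dioxolan-2-one (one of the two trans diastereomers shown) | CCC(=O)[C@H]1OC(=O)O[C@@H]1[C@@H](C)CCC/C(C)=C/CC/C(C)=C/CCc2ccoc2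
F8 | step 8 | threo 4-hydroxy-5-(1-hydroxyalkyl)-3-methylfuran-2(5H)-one | CC1=C(O)[C@@H](OC1=O)[C@H](O)[C@@H](C)CCC/C(C)=C/CC/C(C)=C/CCc1ccoc1
F9 | step 8 | threo 5-(1-hydroxyalkyl)-4-methyl-5-oxo-2,5-dihydrofuran-3-yl octadecanoate | CCCCCCCCCCCCCCCCCC(=O)OC1=C(C)C(=O)O[C@H]1[C@H](O)[C@@H](C)CCC/C(C)=C/CC/C(C)=C/CCc2ccoc2
F10 | step 4 | (2E,6E,10E)-13-(furan-3-yl)-2,6,10-trimethyltrideca-2,6,10-trienal | O=C/C(C)=C/CC/C(C)=C/CC/C(C)=C/CCc1ccoc1
F11 | step 4 | (2E,6E,10E)-13-(furan-3-yl)-2,6,10-trimethyltrideca-2,6,10-trienoic acid | OC(=O)/C(C)=C/CC/C(C)=C/CC/C(C)=C/CCc1ccoc1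
F12 | step 4 | (2S,6E,10E)-13-(furan-3-yl)-2,6,10-trimethyltrideca-6,10-dienoic acid | OC(=O)[C@@H](C)CCC/C(C)=C/CC/C(C)=C/CCc1ccoc1
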